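**Retrosynthetic overview**

1. Locants: ring A (triketone) = C1 (acyl), C2 (enol), C3 (Me, prenyl), C4 (C=O), C5 (spiro), C6 (C=O). Ring B (cyclohexane) = C5, C7H2, C8H, C9H, C10(Me)(OH), C11H2. Ring C (cyclopentane) = C8, C12(Me)(OH), C13H2, C14H2, C9.
2. Enabling feature: C5 lies between the C4 and C6 carbonyls of a 1,3,5-trioxygenated six-ring and carries two CH2 groups (C7, C11). Ring A is therefore a dearomatised phloroglucinol, and ring B is "one phloroglucinol carbon + a 1,5-bis-electrophile". While C1 and C3 are unsubstituted, ring A is locally symmetric and C5 is not yet stereogenic.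
3. Key disconnection: C5–C11 (π-allyl-Pd) and C5–C7 (SN2) are made in one flask from unprotected phloroglucinol and a C10 bromo/allyl chloride.
4. The C10 unit maps onto (R)-linalool, which supplies C12. The relay runs C12 → C8/C9 (zinc-ene) → C10 (hydration on the chair of ring B) → C5 (12-OH locks one arm of ring A as a temporary pyran) → C3 (alkylation on the locked cage). The acyl group with its bought (S)-centre goes on last.
5. Ring order: A (bought as the arene), C (step 3), B (step 5, last skeletal ring). The temporary pyran (step 7) is removed in step 9.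

Key step: step 5

Remark on the chemistry: enolised di- and triketones are drawn as one tautomer. Fast tautomerism makes the two C–O arms of ring A in 9 and 10 equivalent, so C5 is not a stereocentre there.

**Step 1**
Reactants: 1 (R)-(−)-linalool
Product: 2 (2E,6R)-2,6-dimethylocta-2,7-diene-1,6-diol
Conditions: SeO2 (0.3 equiv), t-BuOOH (2 equiv), salicylic acid (cat.), CH2Cl2, 0 °C to rt
Reagents that add atoms: tert-butyl hydroperoxide CC(C)(C)OO
Why: Sharpless catalytic SeO2 allylic oxidation (ene reaction, then [2,3]-shift) should hydroxylate only the (E)-methyl group of the electron-rich trisubstituted alkene and leave the vinyl carbinol and the bought C12 centre untouched.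

**Step 2**
Reactants: 2 (2E,6R)-2,6-dimethylocta-2,7-diene-1,6-diol
Product: 3 (2E,6R)-6-hydroxy-2,6-dimethylocta-2,7-dien-1-yl acetate
Conditions: Ac2O (1.05 equiv), Et3N, DMAP (cat.), CH2Cl2, 0 °C
Reagents that add atoms: acetic anhydride CC(=O)OC(C)=O
Why: DMAP-catalysed acylation discriminates the unhindered primary allylic alcohol from the tertiary carbinol and installs the leaving group for π-allyl formation without touching a stereocentre.

**Step 3**
Reactants: 3 (2E,6R)-6-hydroxy-2,6-dimethylocta-2,7-dien-1-yl acetate
Product: 5 (1R,2S,3S)-2-(bromomethyl)-1-methyl-3-(prop-1-en-2-yl)cyclopentan-1-ol, via zincacycle 4 (not isolated)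
Conditions: Pd(PPh3)4 (5 mol %), Et2Zn (4 equiv), Et2O, rt to 35 °C; excess Et2Zn removed in vacuo; BrCl2CCCl2Br (1.2 equiv), THF, −40 °C to rt; aq NH4Cl
Reagents that add atoms: 1,2-dibromo-1,1,2,2-tetrachloroethane BrC(Cl)(Cl)C(Cl)(Cl)Br; diethylzinc CC[Zn]CC (zinc atom of 4 only)
Why: In this Oppolzer-type Pd-catalysed zinc-ene cyclisation the π-allylpalladium acetate is transmetallated by the ethylzinc alkoxide of the substrate to an allylzinc held on the C12 oxygen, the suprafacial metallo-ene addition to the vinyl group forces CH2Zn and isopropenyl cis, the O–Zn tether puts both on the face of the C12–O bond as the five-membered zincacycle 4 (C8 and C9 set from C12), and the C–Zn bond is then brominated.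

**Step 4**
Reactants: 5 (1R,2S,3S)-2-(bromomethyl)-1-methyl-3-(prop-1-en-2-yl)cyclopentan-1-ol
Product: 6 (1R,2S,3S)-2-(bromomethyl)-3-(3-chloroprop-1-en-2-yl)-1-methylcyclopentan-1-ol
Conditions: Ca(OCl)2, solid CO2, CH2Cl2/H2O, 0 °C
Reagents that add atoms: calcium hypochlorite [Ca+2].[O-]Cl.[O-]Cl
Why: Ene-type allylic chlorination of the only alkene with HOCl made in situ should give the 2-(chloromethyl)allyl unit, because proton loss from the chloronium ion is faster than capture by 12-OH (which would build a strained 2-oxabicyclo[2.2.1]heptane), and the bromide, carbinol and three stereocentres are inert.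

**Step 5**
Reactants: 6 (1R,2S,3S)-2-(bromomethyl)-3-(3-chloroprop-1-en-2-yl)-1-methylcyclopentan-1-ol; 7 phloroglucinol
Product: 9 spiro-dienone (8S,9S,12R) with ring A as 3,5-dihydroxycyclohexa-2,5-dienone and an exocyclic methylene at C10, via C-allylphloroglucinol 8 (not isolated)
Conditions: 7 (3 equiv), Pd(PPh3)4 (5 mol %), K2CO3 (3 equiv), DMF, rt; then NaI (0.2 equiv), 70 °C
Reagents that add atoms: none
Why: Pd(0) ionises the allylic chloride of 6 to a 2-substituted π-allyl complex with two equivalent CH2 termini, phloroglucinolate attacks it through carbon (Tsuji–Trost C-allylation, any aryl allyl ether being re-ionised) to give 8, and on warming the same, now substituted, ring carbon is alkylated by the primary bromide (iodide after Finkelstein exchange). The closest known reactions are the Pd-catalysed exhaustive C-allylation of phloroglucinol to gem-diallyl cyclohexanetriones and the alkylative dearomatisation of phloroglucinols and phenolates (Winstein-type aryl participation). Ring B closes in the 6-exo-tet mode through a chair with C12 equatorial, whereas attack through oxygen would need an eight-membered ring and the free ring carbons cannot reach C7. No new stereocentre is formed: with C1 and C3 unsubstituted the two halves of ring A are equivalent, so the quaternary spiro carbon is built without any facial-selectivity problem, and C8, C9 and C12 are not touched. The step needs allyl chloride before alkyl bromide and mono- before poly-alkylation; the first follows from the inertness of an unactivated β-branched bromide to Pd(PPh3)4 and carbonate at rt, the second from the excess of cheap 7 and the intramolecular second bond. In one flask a flat achiral arene and a C10 unit should thus give the complete tricyclic carbon skeleton, the all-carbon spiro centre and the triketone oxidation level.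

**Step 6**
Reactants: 9 spiro-dienone with exocyclic methylene at C10
Product: 10 spiro-dienone diol (8S,9S,10R,12R)
Conditions: Mn(dpm)3 (10 mol %), PhSiH3 (2 equiv), O2 (1 atm), i-PrOH/CH2Cl2, 0 °C
Reagents that add atoms: dioxygen O=O
Why: Mukaiyama hydration (metal-hydride H-atom transfer to the CH2 terminus, O2 capture of the tertiary C10 radical) addresses only the 1,1-disubstituted alkene, the cyclic β-diketone cannot chelate the catalyst, and in the favoured chair (C12 equatorial on C8, C14 axial on C9) the axial ring-A carbon on C5 shields the syn-axial lobe, so oxygen should enter anti to H-8/H-9 and leave the methyl group cis to them (10R).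

**Step 7**
Reactants: 10 spiro-dienone diol
Product: 11 pyran-locked diketone (12-O bonded to C6; C6=C1 enol ether; C2/C4 diketone; 10-OH free)
Conditions: CSA (10 mol %), 4 Å MS, 1,2-dichloroethane, 50 °C
Reagents that add atoms: none
Why: In this intramolecular acid-catalysed 3-alkoxyenone formation from a vinylogous acid and an alcohol, only the ring-A arm syn to C12 on ring B can be reached by 12-OH, so closure of the six-membered pyran desymmetrises ring A and fixes the spiro centre C5 by geometric necessity, the five-membered ether from 10-OH being the more strained bridged isomer under these reversible conditions.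

**Step 8**
Reactants: 11 pyran-locked diketone
Product: 13 pyran-locked (3R)-3-methyl-3-prenyl diketone, via C3-prenyl enol 12 (not isolated)
Conditions: prenyl acetate (1.05 equiv), Pd(PPh3)4 (5 mol %), THF, 40 °C; then K2CO3 (3 equiv), MeI (3 equiv), DMF, rt
Reagents that add atoms: 3-methylbut-2-en-1-yl acetate CC(=O)OCC=C(C)C; iodomethane CI
Why: Tsuji–Trost prenylation at the unhindered allyl terminus hits C3, the only 1,3-diketone carbon left, and in the following enolate C-methylation C11 is the angular pseudo-axial substituent on ring A while C7 lies in the fused pyran, so MeI should approach C3 anti to C11 (as in angular-methyl-controlled enolate alkylations) and place methyl syn to C7 and prenyl syn to C11 (3R).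

**Step 9**
Reactants: 13 pyran-locked (3R)-3-methyl-3-prenyl diketone
Product: 14 spiro-trione diol (deacyl target)
Conditions: LiOH (5 equiv), THF/H2O, 50 °C; then 1 M HCl to pH 3
Reagents that add atoms: water O
Why: Saponification of the vinylogous ester by addition–elimination at C6 cleaves the C6–O and not the C12–O bond, so C12 keeps its configuration, and irreversible formation of the delocalised trione enolate drives release of the temporary ring.

**Step 10**
Reactants: 14 spiro-trione diol; 15 (S)-2-methylbutanoic acid
Product: 17 target, via enol ester 16 (not isolated)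
Conditions: 15 (1.2 equiv), DCC (1.2 equiv), CH2Cl2, 0 °C, 15 min; then 14, DMAP, rt
Reagents that add atoms: none
Why: Steglich O-acylation of the enol followed by DMAP-mediated O-to-C acyl migration, the standard route from syncarpic-acid-type triones to 2-acyl triketones, can only deliver the acyl group to C1, the tertiary alcohols do not react, and the bought (S)-centre enters last under mild conditions so that it is not epimerised.

**Compound list**

1 | (R)-(−)-linalool | CC(C)=CCC[C@@](C=C)(C)O | starting material
2 | (2E,6R)-2,6-dimethylocta-2,7-diene-1,6-diol | OC/C(C)=C/CC[C@@](C=C)(C)O | intermediate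
3 | (2E,6R)-6-hydroxy-2,6-dimethylocta-2,7-dien-1-yl acetate | CC(=O)OC/C(C)=C/CC[C@@](C=C)(C)O | intermediate
4 | cyclic alkylzinc alkoxide (Zn bridges C7 and 12-O; isopropenyl cis) | [Zn]1C[C@H]2[C@H](CC[C@@]2(C)O1)C(C)=C | intermediate
5 | (1R,2S,3S)-2-(bromomethyl)-1-methyl-3-(prop-1-en-2-yl)cyclopentan-1-ol (OH, CH2Br, isopropenyl all cis) | BrC[C@H]1[C@H](CC[C@@]1(C)O)C(C)=C | intermediate
6 | (1R,2S,3S)-2-(bromomethyl)-3-(3-chloroprop-1-en-2-yl)-1-methylcyclopentan-1-ol | BrC[C@H]1[C@H](CC[C@@]1(C)O)C(=C)CCl | intermediate
7 | phloroglucinol | Oc1cc(O)cc(O)c1 | starting material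
8 | 2-{2-[(1S,2S,3R)-2-(bromomethyl)-3-hydroxy-3-methylcyclopentyl]prop-2-en-1-yl}benzene-1,3,5-triol | BrC[C@H]1[C@H](CC[C@@]1(C)O)C(=C)Cc1c(O)cc(O)cc1O | intermediate
9 | spiro-dienone (8S,9S,12R): cis-hydrindane, exocyclic CH2 at C10, ring A as symmetric dienol-one | O=C1C=C(O)C2(C[C@H]3[C@H](CC[C@@]3(C)O)C(=C)C2)C(O)=C1 | intermediate
10 | spiro-dienone diol (8S,9S,10R,12R): both methyl groups cis to H-8/H-9, both OH groups on the other face | O=C1C=C(O)C2(C[C@H]3[C@H](CC[C@@]3(C)O)[C@](C)(O)C2)C(O)=C1 | intermediate
11 | pyran-locked diketone: 12-O bonded to C6, the arm of C5 syn to C12 | O=C1CC(=O)C=C2O[C@]3(C)CC[C@H]4[C@@H]3C[C@@]12C[C@@]4(C)O | intermediate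
12 | C3-prenyl enol of 11 | O=C1C(CC=C(C)C)=C(O)C=C2O[C@]3(C)CC[C@H]4[C@@H]3C[C@@]12C[C@@]4(C)O | intermediate
13 | pyran-locked (3R)-3-methyl-3-prenyl diketone (Me syn to C7, prenyl syn to C11) | O=C1[C@](C)(CC=C(C)C)C(=O)C=C2O[C@]3(C)CC[C@H]4[C@@H]3C[C@@]12C[C@@]4(C)O | intermediate
14 | spiro-trione diol (target without the C1 acyl group) | C1=C(O)[C@@](C)(CC=C(C)C)C(=O)[C@]2(C[C@H]3[C@H](CC[C@@]3(C)O)[C@](C)(O)C2)C1=O | intermediate
15 | (S)-2-methylbutanoic acid | CC[C@H](C)C(=O)O | starting material
16 | C2 enol (S)-2-methylbutanoate of 14 | C1=C(OC(=O)[C@@H](C)CC)[C@@](C)(CC=C(C)C)C(=O)[C@]2(C[C@H]3[C@H](CC[C@@]3(C)O)[C@](C)(O)C2)C1=O | intermediate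
17 | target | CC[C@H](C)C(=O)C1=C(O)[C@@](C)(CC=C(C)C)C(=O)[C@]2(C[C@H]3[C@H](CC[C@@]3(C)O)[C@](C)(O)C2)C1=O | target

Total step count: 10. Longest linear sequence: 10 steps (from 1).

**Steps most likely to fail**

Step 5. The triphenol may be over-allylated or O-allylated in the first stage. The ipso attack on the β-branched bromide may also be slow enough for intermolecular alkylation to compete.
Fallback: it sets out from 6 and 7 and separates the two bonds. Williamson O-allylation with excess 7 (K2CO3, acetone) gives the mono-allyl aryl ether F1. An aromatic Claisen rearrangement (N,N-diethylaniline, heat) secures the C–C bond; the 2-substituted allyl unit is degenerate, so the [3,3] shift gives 8. Compound 8 is isolated and closed under high dilution with t-BuOK in t-BuOH by phenolate participation. The fallback returns to the route at 9.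

Step 6. Capture of the C10 radical by oxygen may show poor facial selectivity, or the enolised ring A may be oxidised in competition.
Fallback: it sets out from 9 and builds C10 by carbonyl addition on the rigid cage.
- 9 is locked first under the conditions of step 7 to give the pyran-locked methylene compound F2.
- Lemieux–Johnson cleavage (OsO4 cat., NaIO4) of the isolated alkene gives the pyran-locked C10 ketone F3.
- Excess MeMgBr/CeCl3 is then added. The diketone is masked as its magnesium enolate, and the reagent should attack the ketone from the open exo face of the oxabicyclo[3.3.1]nonane cage. This leaves 10-OH endo and returns to the route at 11.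

Step 9. Hydroxide may add only sluggishly at the hindered C6, and retro-Claisen cleavage at the non-enolisable C4 ketone may compete.
Fallback: it sets out from 13 and opens the ring with a better nucleophile. Pyrrolidine (EtOH, 60 °C) exchanges the vinylogous ester for the ring-opened enaminone F4 and releases 12-OH with the C12–O bond intact. Mild aqueous acid (1 M HCl, THF, rt) hydrolyses the enaminone and returns to the route at 14.

**Further compounds**

F1 | step 5 | 5-{2-[(1S,2S,3R)-2-(bromomethyl)-3-hydroxy-3-methylcyclopentyl]prop-2-en-1-yloxy}benzene-1,3-diol | BrC[C@H]1[C@H](CC[C@@]1(C)O)C(=C)COc1cc(O)cc(O)c1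
F2 | step 6 | pyran-locked diketone with exocyclic methylene at C10 | O=C1CC(=O)C=C2O[C@]3(C)CC[C@H]4[C@@H]3C[C@@]12CC4=C
F3 | step 6 | pyran-locked diketone with C10 ketone | O=C1CC(=O)C=C2O[C@]3(C)CC[C@H]4[C@@H]3C[C@@]12CC4=O
F4 | step 9 | C6 pyrrolidinyl enaminone of 14 | O=C1C=C(N2CCCC2)[C@@]3(C[C@H]4[C@H](CC[C@@]4(C)O)[C@](C)(O)C3)C(=O)[C@]1(C)CC=C(C)C
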